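**Plan**

- **Retrosynthetic cuts.** First the side-chain CH2–CH= bond is cut (sp3–sp2 coupling). Then C6 and the side-chain CH2 are raised to two lactone carbonyls: O1–C6 in ring A, and carbinol O–C(side chain) in a temporary ring B. Last, the bonds C5–C(carbinol) and C2–C3 are cut together as two aldol bonds.
- **Enabling feature.** A hidden twofold axis runs through C4 of the oxane ring. The arrays C(carbinol)(Ar)(O)–C5–C6 and C2(Ar)(O1)–C3–CH2 are the same anti-aldol unit with the same hand. The core is therefore a 2,4-disubstituted glutaric acid plus two molecules of one aldehyde.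
- **Forward order.** Glutaryl bis-thioimide; double anti-aldol (chain joined, no ring); cross-lactonisation to a 3,7-dioxabicyclo[3.3.1]nonane-2,6-dione (rings A and B together); ring A carbonyl to CH2 (the oxane); reductive opening of ring B; iodide; Negishi coupling; desilylation.
- **Stereochemistry.** All four stereocentres come from one auxiliary in one step. The bicycle can form only with the C3 and C5 arms cis. It holds both aryl groups equatorial and both α-hydrogens at bridgeheads, so it carries the all-cis array (unfavoured in the free oxane) safely. The E alkene comes from a Takai iodide and is kept in the coupling.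

Key step: step 2

Abbreviations: Ar = 4-(tert-butyldimethylsilyloxy)phenyl. Oxane numbering of the target: O1, C2 (aryl), C3 (side chain), C4, C5 (carbinol arm), C6.

Assumption: the magnesium enolate of the N-acylthiazolidinethione reacts through its non-chelated, dipole-opposed conformer. This is the same α-face as in the boron-mediated oxazolidinone syn aldol. If the sense were the opposite, the (R)-auxiliary would be used with no other change.

**Step 1**
Reactants: 1 (S)-4-benzyl-1,3-thiazolidine-2-thione; 2 glutaryl dichloride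
Product: 3 1,5-bis[(4S)-4-benzyl-2-thioxo-1,3-thiazolidin-3-yl]pentane-1,5-dione
Conditions: 1 (2.05 equiv), Et3N, DMAP (cat.), CH2Cl2, 0 °C to rt
Reagents that add atoms: none
Why: N-acylation of a thiazolidinethione with an acid chloride is standard, both acyl ends react alike to give the twofold-symmetric bis-thioimide, and no stereocentre is touched.

**Step 2**
Reactants: 3 bis-thioimide; 4 4-(tert-butyldimethylsilyloxy)benzaldehyde
Product: 6 (2S,4S)-1,5-bis[(4S)-4-benzyl-2-thioxo-1,3-thiazolidin-3-yl]-2,4-bis[(R)-Ar(trimethylsilyloxy)methyl]pentane-1,5-dione, via mono-aldol silyl ether 5 (not isolated)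
Conditions: 4 (2.4 equiv), MgBr2·OEt2 (20 mol %), Et3N (4 equiv), TMSCl (3 equiv), EtOAc, 23 °C; filtration through silica
Reagents that add atoms: chlorotrimethylsilane, C[Si](C)(C)Cl
Why: MgBr2 and Et3N enolise each thioimide softly to its (Z)-magnesium enolate, which adds reversibly to 4, and TMSCl silylates the magnesium aldolate, which makes the addition irreversible and frees the metal for turnover (magnesium halide-catalysed direct anti-aldol reaction of N-acylthiazolidinethiones with aromatic aldehydes, run here at both homotopic α-CH2 groups). The step closes no ring. The α-carbons (future C3 and C5) are set by the benzyl group of the auxiliary, which shields one face of the dipole-opposed enolate, and the two oxygen-bearing carbons (future C2 and carbinol C) are set by the boat-like transition state that gives the anti relation. Because both auxiliaries have the same hand, the second addition (5 to 6) repeats the first and should give the twofold-symmetric isomer, while a wrong event at either end ends in a separable diastereomer and not in the enantiomer. The step needs double rather than single addition, secured by excess 4 and TMSCl, and it needs freedom from self-condensation, secured because 4 has no α-hydrogen and a Dieckmann closure of a glutarate would give a four-membered ring. One of the two new bonds becomes the C5–C(carbinol) bond and the other becomes the C2–C3 bond of the oxane.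

**Step 3**
Reactants: 6 bis-aldol bis-silyl ether
Product: 9 (1S,4R,5S,8R)-4,8-di-Ar-3,7-dioxabicyclo[3.3.1]nonane-2,6-dione, via diol 7 (not isolated), via monolactone 8 (not isolated)
Conditions: THF/1 N HCl (5:1), rt; then Et3N, DMAP (cat.), CH2Cl2, rt
Reagents that add atoms: none
Why: Dilute acid removes the TMS ethers, and each benzylic hydroxyl then attacks the thioimide carbonyl of the other half (6-exo-trig acyl transfer with the thiazolidinethione as leaving group), which is possible only for cis C3 and C5 arms and should give the chair–chair bicycle with equatorial aryl groups and bridgehead α-hydrogens that cannot epimerise.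

**Step 4**
Reactants: 9 bis-lactone
Product: 10 (1S,4R,5S,8R)-6-hydroxy-4,8-di-Ar-3,7-dioxabicyclo[3.3.1]nonan-2-one as an anomeric mixture
Conditions: iBu2AlH (1.0 equiv), CH2Cl2, −78 °C; aq. potassium sodium tartrate
Reagents that add atoms: none
Why: Partial reduction of a lactone to the lactol at low temperature is routine, and because the two carbonyl groups are homotopic any single reduction gives the same lactol, so conversion is limited to hold back double reduction and recovered 9 is recycled.

**Step 5**
Reactants: 10 lactol-lactone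
Product: 11 (1S,4R,5R,8R)-4,8-di-Ar-3,7-dioxabicyclo[3.3.1]nonan-2-one
Conditions: Et3SiH, BF3·OEt2, CH2Cl2, −78 to −40 °C
Reagents that add atoms: none
Why: Ionic reduction of a lactol (oxocarbenium ion, then silane hydride) turns C6 into the ether CH2 without creating a stereocentre, lactone ring B is inert, and any reversible benzylic ionisation would return the equatorial aryl group that the bicycle prefers.

**Step 6**
Reactants: 11 ether-lactone
Product: 12 [(2R,3R,5R)-2-Ar-5-[(R)-Ar(hydroxy)methyl]oxan-3-yl]methanol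
Conditions: LiBH4, THF, MeOH (1 equiv), 0 °C to rt
Reagents that add atoms: none
Why: Borohydride reduction of the lactone to the diol opens the temporary ring B and sets free the carbinol and the side-chain CH2OH, while the four stereocentres and the aryl silyl ethers are not affected.

**Step 7**
Reactants: 12 diol
Product: 13 (R)-Ar[(3R,5S,6R)-6-Ar-5-(iodomethyl)oxan-3-yl]methanol
Conditions: I2 (1.1 equiv), PPh3, imidazole, CH2Cl2, 0 °C
Reagents that add atoms: iodine, [I][I]
Why: Appel-type iodination (Garegg–Samuelsson conditions) prefers the unhindered primary alcohol over the flanked secondary benzylic one, and the near-neutral medium gives no alkoxide that could close a second ether ring.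

**Step 8**
Reactants: 13 iodo alcohol
Product: 14 triethylsilyl ether of 13
Conditions: TESOTf, 2,6-lutidine, CH2Cl2, −78 to 0 °C
Reagents that add atoms: triethylsilyl triflate, CC[Si](CC)(CC)OS(=O)(=O)C(F)(F)F
Why: Silyl triflate with lutidine silylates hindered secondary alcohols reliably, which removes the acidic proton and the internal nucleophile before the organozinc step.

**Step 9**
Reactants: 4 4-(tert-butyldimethylsilyloxy)benzaldehyde
Product: 15 (E)-tert-butyl[4-(2-iodoethenyl)phenoxy]dimethylsilane
Conditions: CrCl2 (6 equiv), CHI3 (2 equiv), THF, 0 °C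
Reagents that add atoms: iodoform, IC(I)I
Why: The Takai olefination of aromatic aldehydes should give the (E)-vinyl iodide through the geminal dichromium reagent, and the aryl silyl ether is inert.

**Step 10**
Reactants: 14 alkyl iodide; 15 vinyl iodide
Product: 17 fully silylated target (three aryl TBS ethers and the carbinol TES ether), via alkylzinc iodide 16 (not isolated)
Conditions: Zn dust (activated by BrCH2CH2Br and TMSCl, cat.), LiCl, THF, 25–40 °C; then 15, Pd(PPh3)4 (5 mol %), THF, rt
Reagents that add atoms: none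
Why: Zinc inserts into the primary C–I bond and the alkylzinc iodide couples with the vinyl iodide under zerovalent palladium catalysis (Negishi coupling) with retention of the E geometry, while the silyl ethers and the benzylic ether are inert and no stereocentre is involved.

**Step 11**
Reactants: 17 silylated target
Product: 18 target, (2R,3S,5R)-oxane with (R)-carbinol
Conditions: Bu4NF (5 equiv), AcOH (5 equiv), THF, 0 °C to rt
Reagents that add atoms: none
Why: Fluoride cleaves all four silyl ethers, and the acetic acid buffer keeps the phenoxide level low, so that no quinone methide should form from the 4-hydroxybenzylic ether and alcohol and C2 stays as set.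

**Compound list**

1 | (S)-4-benzyl-1,3-thiazolidine-2-thione | S=C1N[C@@H](Cc2ccccc2)CS1 | starting material
2 | glutaryl dichloride | O=C(Cl)CCCC(=O)Cl | starting material
3 | 1,5-bis[(4S)-4-benzyl-2-thioxo-1,3-thiazolidin-3-yl]pentane-1,5-dione | O=C(CCCC(=O)N1[C@@H](Cc2ccccc2)CSC1=S)N1[C@@H](Cc2ccccc2)CSC1=S | intermediate
4 | 4-(tert-butyldimethylsilyloxy)benzaldehyde | O=Cc1ccc(O[Si](C)(C)C(C)(C)C)cc1 | starting material
5 | mono-aldol silyl ether, (2S)-α-carbon and (R)-silyloxy carbon | S=C1SC[C@H](Cc2ccccc2)N1C(=O)[C@H]([C@@H](O[Si](C)(C)C)c1ccc(O[Si](C)(C)C(C)(C)C)cc1)CCC(=O)N1[C@@H](Cc2ccccc2)CSC1=S | intermediate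
6 | (2S,4S)-bis-thioimide with two (R)-Ar(trimethylsilyloxy)methyl arms | S=C1SC[C@H](Cc2ccccc2)N1C(=O)[C@H]([C@@H](O[Si](C)(C)C)c1ccc(O[Si](C)(C)C(C)(C)C)cc1)C[C@@H]([C@@H](O[Si](C)(C)C)c1ccc(O[Si](C)(C)C(C)(C)C)cc1)C(=O)N1[C@@H](Cc2ccccc2)CSC1=S | intermediate
7 | (2S,4S)-bis-thioimide with two (R)-Ar(hydroxy)methyl arms | S=C1SC[C@H](Cc2ccccc2)N1C(=O)[C@H]([C@@H](O)c1ccc(O[Si](C)(C)C(C)(C)C)cc1)C[C@@H]([C@@H](O)c1ccc(O[Si](C)(C)C(C)(C)C)cc1)C(=O)N1[C@@H](Cc2ccccc2)CSC1=S | intermediate
8 | monolactone from the first ring closure, still carrying one thioimide and one free carbinol | O=C1O[C@@H](c2ccc(O[Si](C)(C)C(C)(C)C)cc2)[C@@H](C(=O)N2[C@@H](Cc3ccccc3)CSC2=S)C[C@H]1[C@@H](O)c1ccc(O[Si](C)(C)C(C)(C)C)cc1 | intermediate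
9 | (1S,4R,5S,8R)-4,8-di-Ar-3,7-dioxabicyclo[3.3.1]nonane-2,6-dione | O=C1O[C@@H](c2ccc(O[Si](C)(C)C(C)(C)C)cc2)[C@@H]2C[C@H]1[C@H](c1ccc(O[Si](C)(C)C(C)(C)C)cc1)OC2=O | intermediate
10 | (1S,4R,5S,8R)-6-hydroxy-4,8-di-Ar-3,7-dioxabicyclo[3.3.1]nonan-2-one, anomeric mixture | O=C1O[C@@H](c2ccc(O[Si](C)(C)C(C)(C)C)cc2)[C@@H]2C[C@H]1[C@H](c1ccc(O[Si](C)(C)C(C)(C)C)cc1)OC2O | intermediate
11 | (1S,4R,5R,8R)-4,8-di-Ar-3,7-dioxabicyclo[3.3.1]nonan-2-one | O=C1O[C@@H](c2ccc(O[Si](C)(C)C(C)(C)C)cc2)[C@@H]2C[C@H]1[C@H](c1ccc(O[Si](C)(C)C(C)(C)C)cc1)OC2 | intermediate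
12 | [(2R,3R,5R)-2-Ar-5-[(R)-Ar(hydroxy)methyl]oxan-3-yl]methanol, all-cis oxane | OC[C@H]1C[C@@H]([C@@H](O)c2ccc(O[Si](C)(C)C(C)(C)C)cc2)CO[C@H]1c1ccc(O[Si](C)(C)C(C)(C)C)cc1 | intermediate
13 | all-cis (2R,3S,5R)-2-Ar-3-(iodomethyl)-5-[(R)-Ar(hydroxy)methyl]oxane | IC[C@H]1C[C@@H]([C@@H](O)c2ccc(O[Si](C)(C)C(C)(C)C)cc2)CO[C@H]1c1ccc(O[Si](C)(C)C(C)(C)C)cc1 | intermediate
14 | triethylsilyl ether of 13 | IC[C@H]1C[C@@H]([C@@H](O[Si](CC)(CC)CC)c2ccc(O[Si](C)(C)C(C)(C)C)cc2)CO[C@H]1c1ccc(O[Si](C)(C)C(C)(C)C)cc1 | intermediate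
15 | (E)-tert-butyl[4-(2-iodoethenyl)phenoxy]dimethylsilane | I/C=C/c1ccc(O[Si](C)(C)C(C)(C)C)cc1 | intermediate
16 | alkylzinc iodide from 14 | I[Zn]C[C@H]1C[C@@H]([C@@H](O[Si](CC)(CC)CC)c2ccc(O[Si](C)(C)C(C)(C)C)cc2)CO[C@H]1c1ccc(O[Si](C)(C)C(C)(C)C)cc1 | intermediate
17 | (2R,3S,5R)-oxane, fully silylated target with E side chain | CC(C)(C)[Si](C)(C)Oc1ccc(/C=C/C[C@H]2C[C@@H]([C@@H](O[Si](CC)(CC)CC)c3ccc(O[Si](C)(C)C(C)(C)C)cc3)CO[C@H]2c2ccc(O[Si](C)(C)C(C)(C)C)cc2)cc1 | intermediate
18 | CNP0182155.1, (2R,3S,5R)-2-(4-hydroxyphenyl)-3-[(E)-3-(4-hydroxyphenyl)prop-2-enyl]-5-[(R)-hydroxy(4-hydroxyphenyl)methyl]oxane | Oc1ccc(/C=C/C[C@H]2C[C@@H]([C@@H](O)c3ccc(O)cc3)CO[C@H]2c2ccc(O)cc2)cc1 | target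

Total steps: 11. Longest linear sequence: 10 (steps 1 to 8, 10 and 11).

**Steps most likely to fail**

**Step 2.**
- *Risk.* The second addition may lag behind the first. Reversible addition of the electron-rich aldehyde before silylation may also erode the anti and facial selectivity.
- *Fallback.* It sets out from 2 and replaces the auxiliary-controlled direct aldol by a catalyst-controlled addition of a preformed nucleophile. Compound 2 is esterified with phenol (Et3N) to diphenyl glutarate F1. LiN(iPr)2 and TMSCl convert this into the bis(ketene silyl acetal) F2. F2 is added twice to 4 in an anti-selective catalytic asymmetric Mukaiyama aldol reaction, giving after acidic work-up the diphenyl ester diol F3. Conditions: Zr(OtBu)4, the antipode of 3,3'-diiodo-1,1'-bi-2-naphthol that delivers the (2S,3R) series, PrOH, toluene, 0 °C. Et3N and DMAP then close both lactone rings with loss of phenol, and the route is rejoined at 9.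

**Step 4.**
- *Risk.* The second carbonyl may be reduced at a rate close to that of the first, so that the product distribution drifts towards the statistical one.
- *Fallback.* It sets out from 9 and uses a self-limiting opening. One equivalent of LiOH (THF/H2O, 0 °C) opens one lactone, and the carboxylate charge and the loss of ring strain protect the other. Careful acidification gives the monolactone hydroxy acid F4. BH3·SMe2 reduces the acid in the presence of the lactone to the lactone diol F5. TsCl in pyridine sulfonylates the primary alcohol to the tosylate F6. NaH (THF, 0 °C) closes the oxane by a 6-exo-tet Williamson reaction of the benzylic alkoxide. The route is rejoined at 11, which also by-passes the Lewis acid of step 5.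

**Step 7.**
- *Risk.* The electron-rich benzylic alcohol may be activated beside the primary one, or the iodo alcohol may close to the bicyclic bis-ether.
- *Fallback.* It sets out from 11 and masks the carbinol before the primary alcohol exists. Me(MeO)NH·HCl with iPrMgCl opens the lactone to the hydroxy Weinreb amide F7. TESOTf and 2,6-lutidine give the silyl ether F8. iBu2AlH at −78 °C gives the aldehyde F9, which is reduced at once with NaBH4 to the primary alcohol F10 to avoid epimerisation at C3. Iodination with I2, PPh3 and imidazole rejoins the route at 14.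

**Further compounds**

F1 | step 2 | diphenyl glutarate | O=C(CCCC(=O)Oc1ccccc1)Oc1ccccc1
F2 | step 2 | bis(ketene silyl acetal) of diphenyl glutarate | C[Si](C)(C)OC(Oc1ccccc1)=CCC=C(Oc1ccccc1)O[Si](C)(C)C
F3 | step 2 | diphenyl (2S,4S)-2,4-bis[(R)-Ar(hydroxy)methyl]pentanedioate | O=C(Oc1ccccc1)[C@H]([C@@H](O)c1ccc(O[Si](C)(C)C(C)(C)C)cc1)C[C@@H]([C@@H](O)c1ccc(O[Si](C)(C)C(C)(C)C)cc1)C(=O)Oc1ccccc1
F4 | step 4 | (2R,3S,5S)-2-Ar-5-[(R)-Ar(hydroxy)methyl]-6-oxooxane-3-carboxylic acid | O=C1O[C@@H](c2ccc(O[Si](C)(C)C(C)(C)C)cc2)[C@@H](C(=O)O)C[C@H]1[C@@H](O)c1ccc(O[Si](C)(C)C(C)(C)C)cc1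
F5 | step 4 | lactone diol, CH2OH in place of the CO2H of F4 | O=C1O[C@@H](c2ccc(O[Si](C)(C)C(C)(C)C)cc2)[C@@H](CO)C[C@H]1[C@@H](O)c1ccc(O[Si](C)(C)C(C)(C)C)cc1
F6 | step 4 | primary tosylate of F5 | O=C1O[C@@H](c2ccc(O[Si](C)(C)C(C)(C)C)cc2)[C@@H](COS(=O)(=O)c2ccc(C)cc2)C[C@H]1[C@@H](O)c1ccc(O[Si](C)(C)C(C)(C)C)cc1
F7 | step 7 | hydroxy Weinreb amide from 11 | CON(C)C(=O)[C@H]1C[C@@H]([C@@H](O)c2ccc(O[Si](C)(C)C(C)(C)C)cc2)CO[C@H]1c1ccc(O[Si](C)(C)C(C)(C)C)cc1
F8 | step 7 | triethylsilyl ether of F7 | CON(C)C(=O)[C@H]1C[C@@H]([C@@H](O[Si](CC)(CC)CC)c2ccc(O[Si](C)(C)C(C)(C)C)cc2)CO[C@H]1c1ccc(O[Si](C)(C)C(C)(C)C)cc1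
F9 | step 7 | oxane-3-carbaldehyde from F8 | O=C[C@H]1C[C@@H]([C@@H](O[Si](CC)(CC)CC)c2ccc(O[Si](C)(C)C(C)(C)C)cc2)CO[C@H]1c1ccc(O[Si](C)(C)C(C)(C)C)cc1
F10 | step 7 | primary alcohol from F9 | OC[C@H]1C[C@@H]([C@@H](O[Si](CC)(CC)CC)c2ccc(O[Si](C)(C)C(C)(C)C)cc2)CO[C@H]1c1ccc(O[Si](C)(C)C(C)(C)C)cc1
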